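We decide how much reagent to load by following every mole of it through this flask.

left-handed substrate 0.020 M; reagent 3.00 equiv; free catalyst 0.092 mol%; precatalyst 0.49 mol%; right-handed substrate 0.020 M; time 15 h

    precatalyst → racemization catalyst (k1 = 0.00130 s⁻¹)
    left-handed substrate + racemization catalyst ⇌ right-handed substrate + racemization catalyst, rate k2*[racemization catalyst]*[left-handed substrate] forward; the back reaction follows from the equilibrium constant (k2 = 506 M⁻¹ s⁻¹)
    2 reagent → self-condensation product (k3 = 0.0146 M⁻¹ s⁻¹)
    reagent + free catalyst + right-handed substrate → free catalyst + right-handed product (k4 = 54.6 M⁻² s⁻¹)
    reagent + free catalyst + left-handed substrate → free catalyst + left-handed product (k5 = 348 M⁻² s⁻¹)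

- free catalyst is single-handed; left-handed substrate and right-handed substrate are mirror images of each other, charged as a racemate, each of them at the stated concentration
- two of one species on the left: rate k times its square, two consumed each time
- the reaction counts as stopped when no species that holds the left-handed substrate and right-handed substrate together changes by six tenths of a point or more over the second half of the time
- run time (flask): 15 h

1. why nothing more happens at 15 h, or that something still does (it is still moving / forward and back rates have come level / the reagent has run out first / no working catalyst is left / all of the left-handed substrate has reacted)
2. how much left-handed product there is at 15 h, in percent of the left-handed substrate and right-handed substrate together charged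
3. how much right-handed substrate there is at 15 h, in percent of the left-handed substrate and right-handed substrate together charged

We read equivalents and loadings on the left-handed substrate, so the flask holds reagent B = 0.0600 M and free catalyst c = 1.84 × 10⁻⁵ M. We keep both substrate hands level, at x each, because the racemization catalyst, formed from the precatalyst with a life of 12.8 min, turns left-handed substrate over at 0.0496 s⁻¹ at full strength, while reagent at its charge removes it at 3.84 × 10⁻⁴ s⁻¹.

With b the reagent present, x falls at κbx, where κ = 0.00370 M⁻¹ s⁻¹, and b falls at δb² + 2κbx, where δ = 0.0292 M⁻¹ s⁻¹. Counting progress as exposure E, the time integral of b, makes both linear: x falls as exp(−κE), and b = (B + D)exp(−δE) − D exp(−κE), with D = 2κx/(δ − κ) at the charge, 0.00581 M. Self-condensation alone gives the reagent a first half-life of 9.51 min, far shorter than 15 h.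

Setting b to zero gives E* = ln(1 + B/D)/(δ − κ) = 95.2 M·s. This E*, the total reagent exposure a flask of this scheme gets before b reaches zero, leaves exp(−κE*) = 70.3% of each hand. The books then close:

| Entry | Reagent |
|---|---|
| Charged | 0.0600 M |
| Into both products | 0.0119 M |
| Into self-condensation product | 0.0481 M |

We therefore commit to right-handed substrate 35.1% and, by the share of 348 M⁻² s⁻¹ in the two constants, left-handed product 25.7%. We answer that the reagent, the limiting reagent here, has run out first: as b nears zero it decays with a life of 2.67 h, shorter than 15 h, while 70.3% of each hand stands.

The forecast gives the reagent has run out first, left-handed product 46.7% and right-handed substrate 23%, on the ground: “I take reagent as 3 equiv of total substrate, 0.12 M, with free catalyst 3.7×10⁻⁵ M.” Our concentrations above differ from these.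

The simulated flask gives the reagent has run out first, left-handed product 25.6% and right-handed substrate 35.2%, with 0.019% of the reagent's charge left at 15.0 h. At 0.114 h the flask's reagent was going 8.1 times as fast into self-condensation product as into left-handed product, and by 1.50 h it stood at 6.56% of its charge. Loading 12.0 equiv in the neighbour flask raises E* from 95.2 M·s to 147 M·s, so exp(−κE*) gives right-handed substrate 29.0%, and that neighbour holds 29.1%.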